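The five-membered ring (C1–C5) of this dauc-8-ene carries oxygen on C2 and C4, 1,3 across the C3 methylene. This is a β-hydroxy ketone pattern once C2 is a carbonyl, so the plan rests on the C3–C4 bond. SmI2 converts a bromoacetyl group on C1 into a regiodefined samarium enolate, which adds to an isobutyryl ketone on C5. One operation closes the cyclopentane trans onto the cycloheptene and creates the tertiary C4 carbinol. The precursor is a cycloheptene (C8=C9) with trans bromoacetyl and isobutyryl arms and silyl ethers on C6 and C10. It is unmasked without base from a γ-lactone that ties C2 to a sacrificial C4 stereocentre.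

Key step: step 14

Numbering (used for all intermediates): C1 quaternary methyl-bearing fusion carbon, C2 acetate carbon, C3 ring CH2, C4 isopropyl carbinol, C5 fusion CH, C6 angelate carbon, C7 CH2, C8 methyl-bearing alkene carbon, C9 alkene CH, C10 benzoate carbon.
Design remark: C10 passes through the key step as a triethylsilyl ether and is benzoylated afterwards. The bromo ketone is released from a lactone, so no γ-keto acid ever has to be activated.
Assumption: C1 of 8–15 forms as an inconsequential epimer mixture that is erased in enolate 17. The SMILES show the epimer with methyl trans to the C5 substituent.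

Step 1
Reactants: 1 (±)-4-methylpent-1-en-3-ol
Product: 2 (S)-4-methylpent-1-en-3-ol
Conditions: Ti(OiPr)4 (0.15 equiv), D-(−)-diisopropyl tartrate (0.2 equiv), t-BuOOH (0.6 equiv), 4 Å MS, CH2Cl2, −20 °C
Reagents that add atoms: none
Why: Sharpless kinetic resolution: with the D-(−)-tartrate the (R)-enantiomer of a 1-alken-3-ol is epoxidised much faster, so the (S)-alcohol, whose carbinol carbon becomes the sacrificial C4 stereocentre, should remain and is separated from the epoxy alcohol.

Step 2
Reactants: 2 (S)-4-methylpent-1-en-3-ol; 3 methacryloyl chloride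
Product: 4 (S)-4-methylpent-1-en-3-yl methacrylate
Conditions: Et3N, 4-dimethylaminopyridine (cat.), CH2Cl2, 0 °C → rt
Reagents that add atoms: none
Why: O-acylation of a secondary alcohol with an acid chloride, which does not touch the stereocentre.

Step 3
Reactants: 4 (S)-4-methylpent-1-en-3-yl methacrylate
Product: 5 (S)-5-isopropyl-3-methylfuran-2(5H)-one
Conditions: second-generation Grubbs catalyst (5 mol %), CH2Cl2 (0.02 M), reflux
Reagents that add atoms: none
Why: Ring-closing metathesis of allyl methacrylates is an established entry to α-methylbutenolides, loss of ethylene drives it and C4 is untouched.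

Step 4
Reactants: 5 (S)-5-isopropyl-3-methylfuran-2(5H)-one; 6 vinylmagnesium bromide
Product: 8 (3R,4R,5S)-5-isopropyl-3-methyl-4-vinyldihydrofuran-2(3H)-one, via silyl ketene acetal 7 (not isolated)
Conditions: CuBr·SMe2 (10 mol %), Me3SiCl, THF, −78 → −40 °C; then 1 M HCl, 0 °C
Reagents that add atoms: none
Why: Copper-catalysed, chlorosilane-accelerated conjugate addition of a vinyl Grignard reagent to a butenolide, in which the nucleophile should enter anti to the C4 isopropyl group and thereby set C5.

Step 5
Reactants: 8 (3R,4R,5S)-5-isopropyl-3-methyl-4-vinyldihydrofuran-2(3H)-one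
Product: 10 (2S,3R,4R)-2-isopropyl-4-methyl-5-oxotetrahydrofuran-3-carbaldehyde, via secondary ozonide 9 (not isolated)
Conditions: O3, CH2Cl2, −78 °C; then Me2S, −78 °C → rt
Reagents that add atoms: ozone [O-][O+]=O
Why: Ozonolysis with reductive work-up cleaves the only alkene to the C6 aldehyde under neutral conditions, so neither C5 epimerisation nor β-elimination of the lactone oxygen on C4 is triggered.

Step 6
Reactants: 10 (2S,3R,4R)-2-isopropyl-4-methyl-5-oxotetrahydrofuran-3-carbaldehyde; 11 2-methylallylmagnesium chloride
Product: 14 γ-lactone carrying at C5 the (S)-1-hydroxy-3-methylbut-3-en-1-yl chain trans to the C4 isopropyl group, via B-methallyldiisopinocampheylborane 12 (not isolated), via diisopinocampheylborinate 13 (not isolated)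
Conditions: (−)-Ipc2BOMe, 11, Et2O, −78 °C → rt; then 10, −78 °C; H2O2, pH 7 buffer, MeOH, 0 °C
Reagents that add atoms: none
Why: Brown asymmetric methallylboration through a closed chair transition state, in which the reagent derived from (+)-α-pinene should give the (6S)-carbinol under reagent control, while the buffered oxidative work-up avoids migration of the lactone to the new hydroxyl.

Step 7
Reactants: 14 C6 alcohol
Product: 15 C6 tert-butyldimethylsilyl ether of 14
Conditions: TBSOTf, 2,6-lutidine, CH2Cl2, −78 → 0 °C
Reagents that add atoms: tert-butyldimethylsilyl triflate CC(C)(C)[Si](C)(C)OS(=O)(=O)C(F)(F)F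
Why: Silyl triflate protection of a hindered secondary alcohol blocks C6 before enolate chemistry and freezes the lactone on the C4 oxygen.

Step 8
Reactants: 15 silyl ether lactone; 16 acrolein
Product: 19 aldol lactone with quaternary C1 (methyl cis to the C5 chain; (S)-1-hydroxyallyl group trans to it), via lithium enolate 17 (not isolated), via lithium aldolate 18 (not isolated)
Conditions: LiN(iPr)2, THF, −78 °C; then 16, −78 °C; AcOH quench at −78 °C
Reagents that add atoms: none
Why: Lithium enolate aldol addition in which acrolein should approach the face of 17 opposite to the C5 chain (sets C1), and the Zimmerman–Traxler chair of the ring-locked enolate with the vinyl group equatorial should place the C10 oxygen syn to the C1 methyl group along the C2–C1–C10–C9 zigzag (sets C10).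

Step 9
Reactants: 19 aldol lactone
Product: 20 trans-fused cycloheptene γ-lactone with free C10 hydroxyl (C10–O cis to the C1 methyl; C6–OTBS cis to H5)
Conditions: second-generation Hoveyda–Grubbs catalyst (5–10 mol %), 1,4-benzoquinone (10 mol %), toluene (0.005 M), 80 °C
Reagents that add atoms: none
Why: Ring-closing metathesis between the vinyl carbinol and the 1,1-disubstituted alkene forms C8=C9 and the seven-membered ring, and the allylic hydroxyl is left free because it accelerates metathesis at the hindered vinyl group.

Step 10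
Reactants: 20 bicyclic hydroxy lactone
Product: 21 C10 triethylsilyl ether of 20
Conditions: TESOTf, 2,6-lutidine, CH2Cl2, −78 → 0 °C
Reagents that add atoms: triethylsilyl triflate CC[Si](CC)(CC)OS(=O)(=O)C(F)(F)F
Why: Silyl triflate protection, with triethylsilyl chosen for C10 because it can later be removed in the presence of the C6 tert-butyldimethylsilyl ether.

Step 11
Reactants: 21 bis-silyl lactone
Product: 22 exocyclic enol ether (C2=C3H2; ring oxygen on C4)
Conditions: Cp2TiMe2 (3 equiv), toluene, 75 °C, dark
Reagents that add atoms: dimethyltitanocene Cp2TiMe2 C[Ti](C)(C1C=CC=C1)C1C=CC=C1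
Why: Petasis methylenation of a lactone carbonyl brings in C3 and gives an enol ether that cannot isomerise into the ring because C1 is quaternary.

Step 12
Reactants: 22 exocyclic enol ether
Product: 23 bromomethyl lactol (C2 hemiketal as an anomer mixture; C3H2Br)
Conditions: NBS (1.05 equiv), NaHCO3, THF–H2O (4:1), 0 °C
Reagents that add atoms: N-bromosuccinimide O=C1CCC(=O)N1Br; water O
Why: Bromohydration of an enol ether, in which the electron-rich C2=C3 bond reacts far faster than the trisubstituted C8=C9 alkene, bromine goes to terminal C3 and water caps the oxocarbenium carbon C2.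

Step 13
Reactants: 23 bromomethyl lactol
Product: 25 cycloheptene with bromoacetyl on C1 and isobutyryl on C5 (trans); C6–OTBS; C10–OTES, via open hydroxy bromo ketone 24 (not isolated)
Conditions: Dess–Martin periodinane, CH2Cl2, rt
Reagents that add atoms: none
Why: Dess–Martin oxidation drains the lactol through its open tautomer 24 and erases the sacrificial C4 stereocentre without base, so C5 and the β-silyloxy group on C6 are safe.

Step 14
Reactants: 25 bromo diketone
Product: 28 trans-hydroazulene β-hydroxy ketone (C2 ketone; C4 tertiary carbinol cis to the C1 methyl), via samarium enolate 26 (not isolated), via samarium aldolate 27 (not isolated)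
Conditions: SmI2 (2.5 equiv, 0.1 M in THF), slow addition of 25, −78 °C; pH 7 buffer at −78 °C
Reagents that add atoms: none
Why: Two one-electron transfers from divalent samarium cleave the C3–Br bond and give the oxygen-bound trivalent samarium enolate 26 at C3 only and without base, so H5 and the β-silyloxy group on C6 are left alone. The enolate carbon then adds to the C4 ketone bound by the same Lewis-acidic metal, and aldolate 27 is held as a six-membered chelate until the cold quench, which suppresses retro-aldol; this is the known SmI2-promoted intramolecular Reformatsky-type aldol of α-halo ketones. The ring closes in the 5-(enolendo)-exo-trig mode, since C2 and C3 both end up inside the new ring; this mode is formally disfavoured for enolates, yet it is the mode by which 1,4-diketones routinely close to cyclopentenones, and it is the one real risk of the route. The trans ring fusion is fixed beforehand by the trans arms on C1 and C5, which can both lie pseudo-equatorial and gauche to each other. At C4 the isopropyl group should turn to the face of H5, away from the C1 methyl group and the C5–C6 bond, so that the oxygen ends up cis to the C1 methyl group as the target requires. Chemoselectivity rests on the much faster reduction of an α-bromo ketone than of a dialkyl ketone, and C10 is a silyl ether rather than an allylic benzoate so that neither reductive C–O cleavage nor acyl transfer to the enolate through a six-membered transition state can compete.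

Step 15
Reactants: 28 β-hydroxy ketone
Product: 30 C2,C4-trans diol, via alkoxydiacetoxyborohydride 29 (not isolated)
Conditions: Me4NBH(OAc)3, MeCN–AcOH, −30 °C
Reagents that add atoms: none
Why: Evans–Saksena reduction, in which the C4 hydroxyl replaces one acetate on boron and hydride is delivered within 29 to the carbonyl face that carries the C4 oxygen, which should give the C2 alcohol trans to the C4 hydroxyl.

Step 16
Reactants: 30 diol
Product: 31 C2 acetate
Conditions: Ac2O, 4-dimethylaminopyridine (cat.), pyridine, CH2Cl2, rt
Reagents that add atoms: acetic anhydride CC(=O)OC(C)=O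
Why: Catalysed acetylation is selective for the secondary C2 hydroxyl because the tertiary C4 carbinol next to the isopropyl group does not react under these conditions.

Step 17
Reactants: 31 C2 acetate
Product: 32 C10 alcohol
Conditions: pyridinium p-toluenesulfonate (cat.), MeOH–CH2Cl2, 0 °C
Reagents that add atoms: none
Why: Mild acid-catalysed methanolysis cleaves a triethylsilyl ether much faster than a tert-butyldimethylsilyl ether and leaves the acetate in place.

Step 18
Reactants: 32 C10 alcohol
Product: 33 C10 benzoate
Conditions: BzCl, 4-dimethylaminopyridine, pyridine, 40 °C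
Reagents that add atoms: benzoyl chloride O=C(Cl)c1ccccc1
Why: Catalysed benzoylation of the neopentyl allylic C10 alcohol, with the tertiary C4 hydroxyl again staying free.

Step 19
Reactants: 33 C10 benzoate
Product: 34 C6 alcohol
Conditions: HF·pyridine, pyridine, THF, 0 °C → rt
Reagents that add atoms: none
Why: Fluoride desilylation under slightly acidic conditions avoids the acyl migration and ester cleavage that basic fluoride sources can cause.

Step 20
Reactants: 34 C6 alcohol; 35 angelic acid
Product: 37 CNP0248576.1, via angelic 2,4,6-trichlorobenzoic anhydride 36 (not isolated)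
Conditions: 35, 2,4,6-trichlorobenzoyl chloride, Et3N, toluene, rt; then 34, toluene, 80 °C
Reagents that add atoms: none
Why: Yamaguchi-type esterification through mixed anhydride 36 without a nucleophilic catalyst is the established way to make angelates without Z to E isomerisation, and only the secondary C6 hydroxyl is acylated.

Compound list
1 | (±)-4-methylpent-1-en-3-ol | C=CC(O)C(C)C | starting material
2 | (S)-4-methylpent-1-en-3-ol | C=C[C@@H](O)C(C)C | intermediate
3 | methacryloyl chloride | C=C(C)C(=O)Cl | starting material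
4 | (S)-4-methylpent-1-en-3-yl methacrylate | C=C[C@@H](OC(=O)C(C)=C)C(C)C | intermediate
5 | (S)-5-isopropyl-3-methylfuran-2(5H)-one | CC(C)[C@@H]1OC(=O)C(C)=C1 | intermediate
6 | vinylmagnesium bromide | C=C[Mg]Br | starting material
7 | trimethylsilyl ketene acetal from the conjugate addition (vinyl trans to isopropyl) | CC(C)[C@@H]1OC(O[Si](C)(C)C)=C(C)[C@H]1C=C | intermediate
8 | (3R,4R,5S)-5-isopropyl-3-methyl-4-vinyldihydrofuran-2(3H)-one | CC(C)[C@@H]1OC(=O)[C@H](C)[C@H]1C=C | intermediate
9 | secondary ozonide of 8 (1,2,4-trioxolane on C5) | CC(C)[C@@H]1OC(=O)[C@H](C)[C@H]1C1OCOO1 | intermediate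
10 | (2S,3R,4R)-2-isopropyl-4-methyl-5-oxotetrahydrofuran-3-carbaldehyde | CC(C)[C@@H]1OC(=O)[C@H](C)[C@H]1C=O | intermediate
11 | 2-methylallylmagnesium chloride | C=C(C)C[Mg]Cl | starting material
12 | (−)-B-(2-methylallyl)diisopinocampheylborane | C=C(C)CB([C@@H]1C[C@@H]2C[C@H]([C@H]1C)C2(C)C)[C@@H]1C[C@@H]2C[C@H]([C@H]1C)C2(C)C | intermediate
13 | diisopinocampheylborinate of 14 | CC(C)[C@@H]1OC(=O)[C@H](C)[C@H]1[C@@H](OB([C@@H]2C[C@@H]3C[C@H]([C@H]2C)C3(C)C)[C@@H]2C[C@@H]3C[C@H]([C@H]2C)C3(C)C)CC(C)=C | intermediate
14 | γ-lactone with (6S)-1-hydroxy-3-methylbut-3-enyl chain on C5 | CC(C)[C@@H]1OC(=O)[C@H](C)[C@H]1[C@@H](O)CC(C)=C | intermediate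
15 | C6 tert-butyldimethylsilyl ether of 14 | CC(C)[C@@H]1OC(=O)[C@H](C)[C@H]1[C@@H](O[Si](C)(C)C(C)(C)C)CC(C)=C | intermediate
16 | acrolein | C=CC=O | starting material
17 | lithium enolate of 15 | CC(C)[C@@H]1OC(O[Li])=C(C)[C@H]1[C@@H](O[Si](C)(C)C(C)(C)C)CC(C)=C | intermediate
18 | lithium aldolate of 19 | CC(C)[C@@H]1OC(=O)[C@](C)([C@@H](O[Li])C=C)[C@H]1[C@@H](O[Si](C)(C)C(C)(C)C)CC(C)=C | intermediate
19 | aldol lactone, quaternary C1, (10S)-allylic alcohol | CC(C)[C@@H]1OC(=O)[C@](C)([C@@H](O)C=C)[C@H]1[C@@H](O[Si](C)(C)C(C)(C)C)CC(C)=C | intermediate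
20 | trans-fused cycloheptene γ-lactone, C10–OH, C6–OTBS | CC(C)(C)[Si](C)(C)O[C@H]1CC(C)=C[C@H](O)[C@@]2(C)C(=O)O[C@@H](C(C)C)[C@H]12 | intermediate
21 | C10 triethylsilyl ether of 20 | CC(C)(C)[Si](C)(C)O[C@H]1CC(C)=C[C@H](O[Si](CC)(CC)CC)[C@@]2(C)C(=O)O[C@@H](C(C)C)[C@H]12 | intermediate
22 | exocyclic enol ether (C2=C3H2) | CC(C)(C)[Si](C)(C)O[C@H]1CC(C)=C[C@H](O[Si](CC)(CC)CC)[C@@]2(C)C(=C)O[C@@H](C(C)C)[C@H]12 | intermediate
23 | bromomethyl lactol (anomer mixture at C2) | CC(C)(C)[Si](C)(C)O[C@H]1CC(C)=C[C@H](O[Si](CC)(CC)CC)[C@@]2(C)C(O)(CBr)O[C@@H](C(C)C)[C@H]12 | intermediate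
24 | open hydroxy bromo ketone tautomer of 23 | CC(C)(C)[Si](C)(C)O[C@H]1CC(C)=C[C@H](O[Si](CC)(CC)CC)[C@@](C)(C(=O)CBr)[C@@H]1[C@@H](O)C(C)C | intermediate
25 | key-step precursor: bromoacetyl on C1, isobutyryl on C5, C6–OTBS, C10–OTES | CC(C)(C)[Si](C)(C)O[C@H]1CC(C)=C[C@H](O[Si](CC)(CC)CC)[C@@](C)(C(=O)CBr)[C@@H]1C(=O)C(C)C | intermediate
26 | diiodosamarium enolate (C2=C3) | CC(C)(C)[Si](C)(C)O[C@H]1CC(C)=C[C@H](O[Si](CC)(CC)CC)[C@@](C)(C(=C)O[Sm](I)I)[C@@H]1C(=O)C(C)C | intermediate
27 | diiodosamarium aldolate | CC(C)(C)[Si](C)(C)O[C@H]1CC(C)=C[C@H](O[Si](CC)(CC)CC)[C@@]2(C)C(=O)C[C@@](O[Sm](I)I)(C(C)C)[C@H]12 | intermediate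
28 | key-step product: hydroazulene β-hydroxy ketone | CC(C)(C)[Si](C)(C)O[C@H]1CC(C)=C[C@H](O[Si](CC)(CC)CC)[C@@]2(C)C(=O)C[C@@](O)(C(C)C)[C@H]12 | intermediate
29 | tetramethylammonium C4-alkoxydiacetoxyborohydride | CC(C)(C)[Si](C)(C)O[C@H]1CC(C)=C[C@H](O[Si](CC)(CC)CC)[C@@]2(C)C(=O)C[C@@](O[BH-](OC(C)=O)OC(C)=O)(C(C)C)[C@H]12.C[N+](C)(C)C | intermediate
30 | C2,C4-trans diol | CC(C)(C)[Si](C)(C)O[C@H]1CC(C)=C[C@H](O[Si](CC)(CC)CC)[C@@]2(C)[C@@H](O)C[C@@](O)(C(C)C)[C@H]12 | intermediate
31 | C2 acetate | CC(C)(C)[Si](C)(C)O[C@H]1CC(C)=C[C@H](O[Si](CC)(CC)CC)[C@@]2(C)[C@@H](OC(C)=O)C[C@@](O)(C(C)C)[C@H]12 | intermediate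
32 | C10 alcohol | CC(C)(C)[Si](C)(C)O[C@H]1CC(C)=C[C@H](O)[C@@]2(C)[C@@H](OC(C)=O)C[C@@](O)(C(C)C)[C@H]12 | intermediate
33 | C10 benzoate | CC(C)(C)[Si](C)(C)O[C@H]1CC(C)=C[C@H](OC(=O)c2ccccc2)[C@@]2(C)[C@@H](OC(C)=O)C[C@@](O)(C(C)C)[C@H]12 | intermediate
34 | C6 alcohol | O[C@H]1CC(C)=C[C@H](OC(=O)c2ccccc2)[C@@]2(C)[C@@H](OC(C)=O)C[C@@](O)(C(C)C)[C@H]12 | intermediate
35 | angelic acid, (Z)-2-methylbut-2-enoic acid | C/C=C(/C)C(=O)O | starting material
36 | angelic 2,4,6-trichlorobenzoic anhydride | C/C=C(/C)C(=O)OC(=O)c1c(Cl)cc(Cl)cc1Cl | intermediate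
37 | CNP0248576.1, (1R,2S,4R,5S,6S,10S)-dauc-8-ene-2,4,6,10-tetrol 2-acetate 6-angelate 10-benzoate | C/C=C(/C)C(=O)O[C@H]1CC(C)=C[C@H](OC(=O)c2ccccc2)[C@@]2(C)[C@@H](OC(C)=O)C[C@@](O)(C(C)C)[C@H]12 | target

Total step count: 20. Longest linear sequence: 20 steps (1 → 37).

Steps most likely to fail

Step 14. Ring closure may lose the race against protonation of the enolate, or it may revert by retro-aldol. The enolendo geometry gives poor orbital overlap, and the acceptor is a hindered ketone. The fallback sets out from 25. Reductive silylation with Zn dust and Me3SiCl in THF should give the regiodefined C2 trimethylsilyl enol ether F1. TiCl4 in CH2Cl2 at −78 °C then activates the C4 ketone for an intramolecular Mukaiyama aldol addition through an open transition state. Aqueous work-up brings the material back to the route at 28.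

Step 8. Facial selectivity at the aldehyde carbon (C10) may be poor if the lithium-bound chair is not dominant. The fallback sets out from 19, used whatever its composition at C10. Dess–Martin oxidation should give the β-keto lactone vinyl ketone F2, which cannot enolise at the quaternary C1. A Corey–Bakshi–Shibata reduction with (R)-2-methyl-CBS-oxazaborolidine and catecholborane in toluene at −78 °C then treats C1 as the large substituent. It resets C10 under reagent control and returns to the route at 19.

Step 11. Methylenation may be slow or incomplete because the lactone carbonyl is shielded by the quaternary C1 and the C10 silyl ether, while the titanium reagent decays thermally. The fallback sets out from 21: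
- MeLi in Et2O at −78 °C should add once to give the methyl lactol F3.
- Dess–Martin oxidation through the open tautomer should give the methyl ketone/isopropyl ketone diketone F4.
- Kinetic deprotonation of the only CH3 ketone site with LiN(SiMe3)2 in the presence of Me3SiCl at −78 °C gives the trimethylsilyl enol ether F1.
- NBS in THF at −78 °C converts F1 into the bromo ketone, rejoining the route at 25.

Further compounds
F1 | step 14 | C2 trimethylsilyl enol ether (C2=C3H2) of the C1 acetyl, C5 isobutyryl cycloheptene | CC(C)(C)[Si](C)(C)O[C@H]1CC(C)=C[C@H](O[Si](CC)(CC)CC)[C@@](C)(C(=C)O[Si](C)(C)C)[C@@H]1C(=O)C(C)C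
F2 | step 8 | C10 vinyl ketone (β-keto lactone) from 19 | CC(C)[C@@H]1OC(=O)[C@](C)(C(=O)C=C)[C@H]1[C@@H](O[Si](C)(C)C(C)(C)C)CC(C)=C
F3 | step 11 | methyl lactol (C2 hemiketal, anomer mixture) | CC(C)(C)[Si](C)(C)O[C@H]1CC(C)=C[C@H](O[Si](CC)(CC)CC)[C@@]2(C)C(C)(O)O[C@@H](C(C)C)[C@H]12
F4 | step 11 | 1,4-diketone with acetyl on C1 and isobutyryl on C5 | CC(C)(C)[Si](C)(C)O[C@H]1CC(C)=C[C@H](O[Si](CC)(CC)CC)[C@@](C)(C(C)=O)[C@@H]1C(=O)C(C)C
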